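The symmetrical ether is cut at a benzylic C–O bond into two identical 2,3,6-tribromo-4,5-dihydroxybenzyl alcohol halves. The hexasubstituted benzene ring of each half is assembled rather than decorated. The feature exploited is the contiguous ring edge C5(OH)–C4(OH)–C3(Br)–C2, a masked 3-bromo-4-methoxyfuran, next to C6(Br)–C1(C7), a masked bromopropiolate. One [4+2] cycloaddition forges C5–C6 and C1–C2 and closes the carbocycle. Acid then severs the C2–O bridge bond, so the furan oxygen surfaces as the C5 phenol. Two bromines, both oxygens and C7 arrive correctly placed. The precursors are an electron-rich β-methoxy-β'-bromofuran and an electron-poor bromoalkynoate.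

Key step: step 3

Remark on the chemistry: in each benzyl half, C1 carries the benzylic carbon C7, C2, C3 and C6 carry bromine, and C4 and C5 carry oxygen. These locants are used for the ring atoms from the cycloaddition onward. The target is achiral. The only stereocentres on the route, the two bridgeheads of 5, are racemic and vanish on aromatisation.

Step 1
Reactants: 1 3,4-dibromofuran
Product: 2 3-bromo-4-methoxyfuran
Conditions: NaOMe (1.0–1.1 equiv, solution in MeOH), CuBr (10 mol %), NMP, 100 °C, sealed vessel, N2; pentane extraction, distillation from base-washed glassware
Reagents that add atoms: sodium methoxide, [Na+].[O-]C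
Why: This is an Ullmann-type copper-catalysed C–O coupling, the established way from β-halofurans and β-halothiophenes to their methyl ethers, and it should stop at the mono-ether because methoxide is limiting and the first methoxy group enriches the ring and slows exchange at the remaining C–Br bond, with unreacted 1 removed by distillation.

Step 2
Reactants: 3 methyl propiolate
Product: 4 methyl 3-bromopropiolate
Conditions: NBS (1.1 equiv), AgNO3 (10 mol %), acetone, rt, dark; filtration, careful concentration (lachrymator), used promptly
Reagents that add atoms: N-bromosuccinimide, O=C1CCC(=O)N1Br
Why: This is the silver-catalysed electrophilic bromination of a terminal alkyne, in which AgNO3 activates the acetylenic C–H toward NBS, and it is the standard preparation of 1-bromoalkynes and leaves the ester untouched.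

Step 3
Reactants: 2 3-bromo-4-methoxyfuran; 4 methyl 3-bromopropiolate (1.3 equiv)
Product: 6 methyl 2,5-dibromo-3-hydroxy-4-methoxybenzoate, via oxanorbornadiene cycloadduct 5 (not isolated)
Conditions: toluene, 70 °C, dark, N2; then 0 °C → rt, BF3·OEt2 (20 mol %)
Reagents that add atoms: none
Why: The methoxy donor raises the furan HOMO and places its largest coefficient on the adjacent α-carbon (future C5), which leads the bonding to the bromine-bearing β-carbon of the ynoate (C6) while the other α-carbon (C2) closes onto the ester-bearing carbon (C1), a concerted, asynchronous, suprafacial normal-demand Diels–Alder reaction with the "para" orientation of a 2-donor diene. The six-membered carbocycle is therefore closed by an intermolecular [4+2] cycloaddition that makes both σ-bonds in one event, the closest known reactions being the additions of furan, 2-methylfuran and 3-alkoxyfurans to 3-bromopropiolates. The two bridgehead stereocentres of 5 are locked relative to each other by the bicycle, arise as a racemate and are erased on aromatisation, so no stereocontrol is needed. BF3 then binds the bridge oxygen and the C2–O bond ionises, because only the C2 cation is a vinylogous oxocarbenium ion (C2–C3=C4–OMe), whereas a C5 cation would carry the methoxy group on the central allyl carbon and would push charge onto the ester-bearing C1. Loss of the C5 proton from the resulting arenium ion gives the phenol, which is the known acid-mediated isomerisation of 7-oxanorbornadienes to phenols. An anhydrous Lewis acid is chosen so that the bromo enol ether of 5 is not hydrolysed to a ketone before the bridge opens.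

Step 4
Reactants: 6 methyl 2,5-dibromo-3-hydroxy-4-methoxybenzoate
Product: 7 methyl 2,3,6-tribromo-5-hydroxy-4-methoxybenzoate
Conditions: Br2 (1.2 equiv), AcOH, rt → 50 °C
Reagents that add atoms: bromine, BrBr
Why: This is an electrophilic aromatic substitution in which C2 is the only unsubstituted ring carbon and lies para to the free C5 hydroxyl, so bromination has one possible site and cannot overrun.

Step 5
Reactants: 7 methyl 2,3,6-tribromo-5-hydroxy-4-methoxybenzoate
Product: 8 2,4,5-tribromo-3-(hydroxymethyl)-6-methoxyphenol
Conditions: i-Bu2AlH (3.5 equiv), CH2Cl2, −78 → 0 °C; cold 1 M HCl work-up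
Reagents that add atoms: none
Why: In this aluminium hydride reduction of an ester, the first equivalent is spent on the phenol, whose aluminium phenoxide sits meta to the ester and does not deactivate it, the small electrophilic hydride tolerates the two ortho bromines, and aryl bromides are inert at this temperature.

Step 6
Reactants: 8 2,4,5-tribromo-3-(hydroxymethyl)-6-methoxyphenol
Product: 10 3,4,6-tribromo-5-(hydroxymethyl)benzene-1,2-diol, via benzylic bromide 9 (not isolated)
Conditions: BBr3 (3.5 equiv), CH2Cl2, −78 °C → rt; ice-water quench, extraction, concentration; then 1,4-dioxane–H2O, 50 °C, N2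
Reagents that add atoms: boron tribromide, BrB(Br)Br (benzylic Br of 9); water, O (benzylic O of 10)
Why: Lewis-acid cleavage of the aryl methyl ether with BBr3 frees the C4 hydroxyl and at the same time converts the benzylic alcohol into bromide 9, which has a para hydroxyl group and should therefore solvolyse readily (SN1) in warm aqueous dioxane to the alcohol.

Step 7
Reactants: 10 3,4,6-tribromo-5-(hydroxymethyl)benzene-1,2-diol (two molecules)
Product: 11 bis(2,3,6-tribromo-4,5-dihydroxybenzyl) ether
Conditions: p-TsOH·H2O (5 mol %), toluene–1,4-dioxane, 0.5 M, reflux, condensate returned through 4 Å molecular sieves, N2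
Reagents that add atoms: none
Why: In this acid-catalysed dehydrative etherification (SN1), the C7 cation is stabilised by the para C4 hydroxyl and captured by the primary alcohol of a second molecule, Friedel–Crafts alkylation is excluded because no ring carbon carries hydrogen, and removal of water drives the equilibrium.

Compound list
1 | 3,4-dibromofuran | Brc1cocc1Br | starting material
2 | 3-bromo-4-methoxyfuran | COc1cocc1Br | intermediate
3 | methyl propiolate | COC(=O)C#C | starting material
4 | methyl 3-bromopropiolate | COC(=O)C#CBr | intermediate
5 | rac-methyl (1R,4R)-3,6-dibromo-5-methoxy-7-oxabicyclo[2.2.1]hepta-2,5-diene-2-carboxylate (one enantiomer drawn, not isolated) | COC(=O)C1=C(Br)[C@@H]2O[C@H]1C(Br)=C2OC | intermediate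
6 | methyl 2,5-dibromo-3-hydroxy-4-methoxybenzoate | COC(=O)c1cc(Br)c(OC)c(O)c1Br | intermediate
7 | methyl 2,3,6-tribromo-5-hydroxy-4-methoxybenzoate | COC(=O)c1c(Br)c(Br)c(OC)c(O)c1Br | intermediate
8 | 2,4,5-tribromo-3-(hydroxymethyl)-6-methoxyphenol | OCc1c(Br)c(Br)c(OC)c(O)c1Br | intermediate
9 | 3,4,6-tribromo-5-(bromomethyl)benzene-1,2-diol (not isolated) | BrCc1c(Br)c(Br)c(O)c(O)c1Br | intermediate
10 | 3,4,6-tribromo-5-(hydroxymethyl)benzene-1,2-diol | OCc1c(Br)c(Br)c(O)c(O)c1Br | intermediate
11 | bis(2,3,6-tribromo-4,5-dihydroxybenzyl) ether | Oc1c(O)c(Br)c(COCc2c(Br)c(O)c(O)c(Br)c2Br)c(Br)c1Br | target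

Total step count: 7. Longest linear sequence: 6 (steps 1, 3, 4, 5, 6, 7).

Steps most likely to fail

Step 3.
- **Risk:** The bromoalkyne may be lost to thermal decomposition. It may also be consumed by addition–elimination at its C–Br carbon, a net alkynylation of the furan, before the ring closes. Enol ether hydrolysis may compete with bridge opening.
- **Fallback:** It sets out from 2 and 3 and introduces the C6 bromine by aromatic substitution instead of through the alkyne.
  - Furan 2 is heated in a large excess of the thermally robust methyl propiolate 3. The same donor–acceptor orientation should give racemic methyl 6-bromo-5-methoxy-7-oxabicyclo[2.2.1]hepta-2,5-diene-2-carboxylate F1.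
  - Catalytic BF3·OEt2 should isomerise this, by the same methoxy-assisted C2–O scission, to methyl 3-bromo-5-hydroxy-4-methoxybenzoate F2.
  - The two open positions of F2, C2 (para) and C6 (ortho) to the free phenol, are both brominated with Br2 (2.5 equiv) in AcOH.
- **Return:** The route is rejoined at 7.

Step 1.
- **Risk:** The copper-mediated exchange may run on to the dimethoxyfuran or be accompanied by hydrodebromination. The volatile, acid-labile product may then be lost on separation from a statistical mixture.
- **Fallback:** It sets out from 1 and fixes mono-functionalisation by stoichiometry.
  - Bromine–lithium exchange with one equivalent of n-BuLi (Et2O, −78 °C), trapping with B(OMe)3 and mild aqueous hydrolysis should give (4-bromofuran-3-yl)boronic acid F3.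
  - F3 is methoxylated under Chan–Lam conditions (Cu(OAc)2, DMAP, MeOH, 4 Å molecular sieves, air, rt).
- **Return:** The route is rejoined at 2.

Step 7.
- **Risk:** The dehydration is an equilibrium that may stall. Phenolic oxygen may compete with the benzylic hydroxyl for the cation and start oligomerisation. The catechol may oxidise on prolonged heating.
- **Fallback:** It sets out from 9 and 10 and replaces the reversible dehydration with an irreversible substitution.
  - Part of the material of step 6 is stopped after the cold aqueous quench, so that bromide 9 is isolated.
  - Bromide 9 is combined with a slight excess of alcohol 10 in dry THF at rt → 40 °C. 2,6-Di-tert-butyl-4-methylpyridine serves as a non-nucleophilic acid scavenger that is too weak to deprotonate the phenols appreciably.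
  - Any adventitious hydrolysis of 9 only regenerates 10.
- **Return:** The route is rejoined at 11, and no compound outside the list is made (F0).

Further compounds
F1 | step 3 | rac-methyl (1R,4S)-6-bromo-5-methoxy-7-oxabicyclo[2.2.1]hepta-2,5-diene-2-carboxylate (one enantiomer drawn) | COC(=O)C1=C[C@@H]2O[C@H]1C(Br)=C2OC
F2 | step 3 | methyl 3-bromo-5-hydroxy-4-methoxybenzoate | COC(=O)c1cc(Br)c(OC)c(O)c1
F3 | step 1 | (4-bromofuran-3-yl)boronic acid | OB(O)c1cocc1Br
F0 | step 7 | none | none
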